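**Assumption:** the target is a planar, achiral flavone with no stereocentres, so there is no enantiomer to control. It is delivered as the free hydrogen sulfate drawn, via its ammonium salt.

## Retrosynthetic overview

1. Target 17 ← removal of two MOM ethers (acid) and then the trichloroethyl (TCE) sulfate mask (Zn) from the protected flavone 15.
2. 15 ← one Rh(III) formyl C–H alkynylation/6-endo oxa-Michael annulation of salicylaldehyde 6 with bromoalkyne 14. This forms C4–C3 and O1–C2; the pyranone ring is made last and both benzene rings arrive intact.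
3. 6 ← resorcinol: ortho-lithiation/oxygenation at C2, O-methylation, Ir C–H borylation/oxidation, ortho-formylation. The symmetric phenol 5 has a single free OH, which fixes the 6-OMe regiochemistry.
4. 14 ← 4-iodophenol + TMS-acetylene (Sonogashira), then early sulfation as the acid-stable TCE diester (reagent made from trichloroethanol + SO2Cl2), then bromodesilylation.

## Route

**Step 1**
Reactants: 1, resorcinol
Product: 2, 1,3-bis(methoxymethoxy)benzene
Conditions: MOMCl (2.5 equiv), i-Pr2NEt, CH2Cl2, 0 °C → rt
Reagents that add atoms: chloromethyl methyl ether, COCCl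
Why: Double O-alkylation (MOM protection); MOM is a strong ortho-directing group, has no aryl C–H to compete in the later Ir borylation, and is cleaved by acid that the masked sulfate tolerates.

**Step 2**
Reactants: 2, 1,3-bis(methoxymethoxy)benzene
Product: 3, 2,6-bis(methoxymethoxy)phenol
Conditions: n-BuLi, THF, 0 °C → rt; B(OMe)3, −78 °C → rt; then 30% H2O2, AcOH, 0 °C
Reagents that add atoms: hydrogen peroxide, OO (trimethyl borate is transient)
Why: Directed ortho-metalation; the C2–H flanked by two OMOM groups is lithiated selectively, and borate trapping with oxidative C–B to C–O migration gives the phenol.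

**Step 3**
Reactants: 3, 2,6-bis(methoxymethoxy)phenol
Product: 4, 2-methoxy-1,3-bis(methoxymethoxy)benzene
Conditions: MeI, K2CO3, DMF, rt → 40 °C
Reagents that add atoms: iodomethane, CI
Why: Williamson O-methylation of the only free phenol installs the future 6-OMe.

**Step 4**
Reactants: 4, 2-methoxy-1,3-bis(methoxymethoxy)benzene
Product: 5, 4-methoxy-3,5-bis(methoxymethoxy)phenol
Conditions: [Ir(OMe)(cod)]2 (1.5 mol %), 3,4,7,8-Me4-phen (3 mol %), B2pin2 (0.8 equiv), THF, 80 °C; then aq. H2O2, NaOH, THF, 0 °C; Na2S2O3 quench, pH 6
Reagents that add atoms: hydrogen peroxide, OO (B2pin2 is transient)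
Why: Sterically controlled Ir-catalysed C–H borylation occurs only at C5, the sole aryl C–H with no ortho substituent, and oxidation of the ArBpin gives the phenol; the product is symmetric, so its two ortho C–H positions are equivalent.

**Step 5**
Reactants: 5, 4-methoxy-3,5-bis(methoxymethoxy)phenol
Product: 6, 2-hydroxy-5-methoxy-4,6-bis(methoxymethoxy)benzaldehyde
Conditions: MgCl2, Et3N, (CH2O)n, MeCN, reflux
Reagents that add atoms: paraformaldehyde (as formaldehyde), C=O
Why: Magnesium-phenoxide-directed ortho-formylation (Casnati–Skattebøl); the para position is blocked by OMe, the two ortho sites are equivalent, and the first CHO deactivates against a second.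

**Step 6**
Reactants: 7, 4-iodophenol; 8, ethynyltrimethylsilane
Product: 9, 4-[(trimethylsilyl)ethynyl]phenol
Conditions: PdCl2(PPh3)2 (2 mol %), CuI (4 mol %), Et3N, THF, rt
Reagents that add atoms: none
Why: Sonogashira coupling at the aryl iodide proceeds at room temperature and tolerates the free phenol.

**Step 7**
Reactants: 10, 2,2,2-trichloroethanol; 11, sulfuryl chloride
Product: 12, 2,2,2-trichloroethyl chlorosulfate
Conditions: pyridine, Et2O, −78 °C → rt; distil
Reagents that add atoms: none
Why: Chlorosulfation of the alcohol by substitution at S(VI); one S–Cl is kept for transfer to the phenol.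

**Step 8**
Reactants: 9, 4-[(trimethylsilyl)ethynyl]phenol; 12, 2,2,2-trichloroethyl chlorosulfate
Product: 13, 2,2,2-trichloroethyl 4-[(trimethylsilyl)ethynyl]phenyl sulfate
Conditions: Et3N, DMAP, THF, 0 °C → rt
Reagents that add atoms: none
Why: DMAP-catalysed sulfuryl transfer to the phenoxide gives a neutral mixed sulfate diester that is stable to acid and to the later metal-catalysed steps.

**Step 9**
Reactants: 13, 2,2,2-trichloroethyl 4-[(trimethylsilyl)ethynyl]phenyl sulfate
Product: 14, 4-(bromoethynyl)phenyl 2,2,2-trichloroethyl sulfate
Conditions: NBS (1.2 equiv), AgNO3 (15 mol %), acetone, rt, dark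
Reagents that add atoms: N-bromosuccinimide, O=C1CCC(=O)N1Br
Why: Ag(I)-catalysed bromodesilylation converts C–Si to C–Br under neutral conditions that leave the TCE sulfate untouched.

**Step 10**
Reactants: 6, 2-hydroxy-5-methoxy-4,6-bis(methoxymethoxy)benzaldehyde; 14, 4-(bromoethynyl)phenyl 2,2,2-trichloroethyl sulfate (1.2 equiv)
Product: 15, 2,2,2-trichloroethyl 4-[6-methoxy-5,7-bis(methoxymethoxy)-4-oxo-4H-chromen-2-yl]phenyl sulfate
Conditions: [Cp*RhCl2]2 (2.5 mol %), AgSbF6 (10 mol %), CsOAc (1.5 equiv), DCE, 50 °C; then DMAP (20 mol %), 50 °C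
Reagents that add atoms: none
Why: Proposed new method: a redox-neutral Rh(III) formyl C–H alkynylation/annulation in which phenoxide-directed, acetate-assisted cleavage of the aldehyde C–H gives a five-membered acyl-rhodacycle, regioselective 1,2-insertion of the bromoalkyne (acyl to the C–Br carbon, Rh to the aryl-bearing carbon) and β-bromide elimination release the o-hydroxyaryl ynone and Rh(III)–Br without external oxidant (CsOAc takes up HBr and regenerates Rh–OAc), and the phenol then closes 6-endo-dig onto the ynone (DMAP-assisted oxa-Michael) to give the 2-arylchromone, forming C4–C3 and O1–C2 in one operation; the closest known reaction types are Cp*Rh(III)/Ir(III) formyl C–H alkynylation of salicylaldehydes with silyl-ethynylbenziodoxolones, Rh(III) C–H alkynylation of arenes with bromoalkynes, and Rh(III) oxidative annulation of salicylaldehydes with internal alkynes to chromones, and the new element is using an aryl bromoalkyne as both alkyne and internal oxidant to deliver a flavone directly.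

**Step 11**
Reactants: 15, the bis-MOM flavone TCE sulfate
Product: 16, 4-(5,7-dihydroxy-6-methoxy-4-oxo-4H-chromen-2-yl)phenyl 2,2,2-trichloroethyl sulfate
Conditions: 3 M aq. HCl, MeOH/THF, 45 °C
Reagents that add atoms: none
Why: Acid-catalysed acetal hydrolysis removes both aryl MOM ethers; the aryl methyl ether, the flavone and the TCE sulfate diester are acid-stable, and the sulfate is still masked so it cannot solvolyse.

**Step 12**
Reactants: 16, the 5,7-dihydroxyflavone TCE sulfate
Product: 17, hispidulin 4'-sulfate
Conditions: Zn dust, HCO2NH4, MeOH/THF, rt; filter; Dowex 50W (H+), MeOH/H2O, 0 °C; lyophilise (store cold or keep as the ammonium salt)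
Reagents that add atoms: none
Why: Zinc-mediated reductive β-elimination of the trichloroethyl group (loss of chloride and 1,1-dichloroethene) frees the aryl sulfate monoester under neutral conditions without touching the flavone or the phenols; cold H+ exchange gives the free acid.

## Compound list

1 | resorcinol | Oc1cccc(O)c1 | starting material
2 | 1,3-bis(methoxymethoxy)benzene | COCOc1cccc(OCOC)c1 | intermediate
3 | 2,6-bis(methoxymethoxy)phenol | COCOc1cccc(OCOC)c1O | intermediate
4 | 2-methoxy-1,3-bis(methoxymethoxy)benzene | COCOc1cccc(OCOC)c1OC | intermediate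
5 | 4-methoxy-3,5-bis(methoxymethoxy)phenol | COCOc1cc(O)cc(OCOC)c1OC | intermediate
6 | 2-hydroxy-5-methoxy-4,6-bis(methoxymethoxy)benzaldehyde | O=Cc1c(O)cc(OCOC)c(OC)c1OCOC | intermediate
7 | 4-iodophenol | Oc1ccc(I)cc1 | starting material
8 | ethynyltrimethylsilane | C#C[Si](C)(C)C | starting material
9 | 4-[(trimethylsilyl)ethynyl]phenol | C[Si](C)(C)C#Cc1ccc(O)cc1 | intermediate
10 | 2,2,2-trichloroethanol | OCC(Cl)(Cl)Cl | starting material
11 | sulfuryl chloride | O=S(=O)(Cl)Cl | starting material
12 | 2,2,2-trichloroethyl chlorosulfate | O=S(=O)(Cl)OCC(Cl)(Cl)Cl | intermediate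
13 | 2,2,2-trichloroethyl 4-[(trimethylsilyl)ethynyl]phenyl sulfate | C[Si](C)(C)C#Cc1ccc(OS(=O)(=O)OCC(Cl)(Cl)Cl)cc1 | intermediate
14 | 4-(bromoethynyl)phenyl 2,2,2-trichloroethyl sulfate | BrC#Cc1ccc(OS(=O)(=O)OCC(Cl)(Cl)Cl)cc1 | intermediate
15 | 2,2,2-trichloroethyl 4-[6-methoxy-5,7-bis(methoxymethoxy)-4-oxo-4H-chromen-2-yl]phenyl sulfate | COCOc1cc2oc(-c3ccc(OS(=O)(=O)OCC(Cl)(Cl)Cl)cc3)cc(=O)c2c(OCOC)c1OC | intermediate
16 | 4-(5,7-dihydroxy-6-methoxy-4-oxo-4H-chromen-2-yl)phenyl 2,2,2-trichloroethyl sulfate | COc1c(O)cc2oc(-c3ccc(OS(=O)(=O)OCC(Cl)(Cl)Cl)cc3)cc(=O)c2c1O | intermediate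
17 | hispidulin 4'-sulfate | COc1c(O)cc2oc(-c3ccc(OS(=O)(=O)O)cc3)cc(=O)c2c1O | target

## Step count

Total steps: 12.
Longest linear sequence: 8 (steps 1–5, 10, 11, 12). The aryl branch (steps 6, 8, 9) and the reagent branch (step 7) join it at step 10.

## Steps most likely to fail, with fallbacks

1. **Step 10 (proposed Rh annulation).** Risks are decarbonylation of the acyl-rhodium, slow turnover with the di-ortho-substituted aldehyde, and 5-exo (aurone) closure. Fallback, known chemistry: Pd-catalysed carbonylative Sonogashira annulation. Iodinate phenol 5 (NIS) instead of formylating it, protodesilylate 13 to the terminal alkyne (TBAF/AcOH), and couple the two under CO (1 atm) with PdCl2(PPh3)2 and amine base, closing the ynone 6-endo with DMAP to reach 15.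

2. **Step 4 (Ir C–H borylation/oxidation).** The trialkoxyarene is electron-rich and may borylate slowly, and phenol 5 is oxidation-prone. Fallback: functionalise the same carbon by electrophilic substitution. Brominate phenol 3 para to OH (NBS, MeCN, 0 °C), O-methylate, then Br/Li exchange (n-BuLi, −78 °C), B(OMe)3 and H2O2 to give 5. This costs one extra step.

3. **Step 12 (sulfate unmasking and isolation).** Zinc salts chelate the 5-hydroxy-4-keto unit and the free aryl hydrogen sulfate hydrolyses easily. Fallback: change the sulfate mask to a neopentyl ester, installed on 9 with neopentyl chlorosulfate (from neopentyl alcohol + SO2Cl2). It survives steps 9–11 and is removed last by SN2 dealkylation (NaN3, DMF, 70 °C), giving the sulfate salt with no reductant or metal.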